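## Retrosynthetic overview

- The target is reached by global deprotection of a cis,cis-bis(2,3-dihydrobenzofuran): BCl3 removes the two PMB (4-methoxybenzyl) ethers, then BBr3 cleaves five methyl ethers and epimerises C2.
- Key disconnection: the C2–C3 bonds of both dihydrofurans are cut at once (ring D fused to the stilbene-bearing benzo ring A, ring E fused to the central benzo ring B). This leads back to an achiral bis(diaryldiazomethane), made from the bis(hydrazone) of a diaryl diketone. Forward, a two-fold Rh-carbene 1,5 C–H insertion closes both rings and sets all four stereocentres.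
- Enabling feature: each C2 is an O–CH(4-oxyphenyl) carbon, so it can pre-exist as the benzylic CH2 of a PMB ether on the oxygen ortho to C3a, five atoms from the diarylmethine C3 (the carbene carbon). C3a of rings A and B lies between two equivalent oxygens (O1 and the 4-OH), so two identical PMB ethers per ring suffice: one becomes C2 with its aryl group, the other protects the 4-OH. Both dihydrofurans are (2S,3S), so one chiral catalyst serves both.
- The diketone comes from two aryllithium couplings of one building block, 4-bromo-3,5-bis(PMB-oxy)benzaldehyde: ring B as its dimethyl acetal with a ring C Weinreb amide, ring A after Horner–Wadsworth–Emmons olefination to the stilbene.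
- Ring order: no ring is made before the key step; rings E and D are formed together in it.

Key step: step 10

Assumption 1: Rh2(PTAD)4, dirhodium tetrakis[2-(1-adamantyl)-2-phthalimidoacetate], is taken as the enantiomer that delivers the 3S configuration at both diarylmethine carbons.
Assumption 2: N,3,5-trimethoxy-N-methylbenzamide is taken as a catalogue compound (otherwise one step from 3,5-dimethoxybenzoyl chloride).

## Route

Step 1
Reactants: 1 methyl 4-bromo-3,5-dihydroxybenzoate; 2 4-methoxybenzyl chloride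
Product: 3 methyl 4-bromo-3,5-bis[(4-methoxybenzyl)oxy]benzoate
Conditions: 2 (2.4 equiv), K2CO3 (3 equiv), KI (cat.), DMF, 60 °C
Reagents that add atoms: 4-methoxybenzyl chloride (second equivalent of 2), COc1ccc(CCl)cc1
Why: Two-fold Williamson etherification should alkylate both phenols, one molecule of 2 per hydroxyl, and the two identical PMB ethers later supply C2 with its 4-oxyphenyl group and the protecting group of the 4-OH.

Step 2
Reactants: 3 methyl 4-bromo-3,5-bis[(4-methoxybenzyl)oxy]benzoate
Product: 4 {4-bromo-3,5-bis[(4-methoxybenzyl)oxy]phenyl}methanol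
Conditions: i-Bu2AlH (2.5 equiv), CH2Cl2, −78 → 0 °C; aq. potassium sodium tartrate
Reagents that add atoms: none
Why: Hydride reduction of the ester to the benzylic alcohol should leave the aryl bromide and the benzyl ethers untouched.

Step 3
Reactants: 4 {4-bromo-3,5-bis[(4-methoxybenzyl)oxy]phenyl}methanol
Product: 5 4-bromo-3,5-bis[(4-methoxybenzyl)oxy]benzaldehyde
Conditions: MnO2 (activated, excess), CH2Cl2, rt
Reagents that add atoms: none
Why: MnO2 oxidation of a benzylic alcohol should stop at the aldehyde.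

Step 4
Reactants: 5 4-bromo-3,5-bis[(4-methoxybenzyl)oxy]benzaldehyde; 6 diethyl (4-methoxybenzyl)phosphonate
Product: 7 (E)-2-bromo-1,3-bis[(4-methoxybenzyl)oxy]-5-[2-(4-methoxyphenyl)ethenyl]benzene (ring A bromide)
Conditions: KOtBu, THF, 0 °C → rt
Reagents that add atoms: none
Why: Horner–Wadsworth–Emmons olefination of an aryl aldehyde with a benzylic phosphonate should give the E-stilbene through the thermodynamically preferred anti elimination.

Step 5
Reactants: 5 4-bromo-3,5-bis[(4-methoxybenzyl)oxy]benzaldehyde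
Product: 8 2-bromo-5-(dimethoxymethyl)-1,3-bis[(4-methoxybenzyl)oxy]benzene (ring B bromide)
Conditions: HC(OMe)3, TsOH·H2O (cat.), MeOH, rt; Et3N quench
Reagents that add atoms: trimethyl orthoformate, COC(OC)OC
Why: Acid-catalysed acetalisation masks the aldehyde against the aryllithium of the next step under conditions too mild to touch the PMB ethers.

Step 6
Reactants: 8 2-bromo-5-(dimethoxymethyl)-1,3-bis[(4-methoxybenzyl)oxy]benzene; 9 N,3,5-trimethoxy-N-methylbenzamide
Product: 13 4-(3,5-dimethoxybenzoyl)-3,5-bis[(4-methoxybenzyl)oxy]benzaldehyde, via aryllithium 10 (not isolated), via tetrahedral lithium adduct 11 (not isolated), via ketone dimethyl acetal 12 (not isolated)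
Conditions: n-BuLi, THF, −78 °C; 9, −78 → −20 °C; then 1 M HCl, THF, rt
Reagents that add atoms: water, O
Why: Bromine–lithium exchange followed by Weinreb ketone synthesis should give the diaryl ketone without over-addition (stable chelated adduct, hindered ketone), and the acidic work-up hydrolyses the dimethyl acetal to the aldehyde.

Step 7
Reactants: 7 (E)-2-bromo-1,3-bis[(4-methoxybenzyl)oxy]-5-[2-(4-methoxyphenyl)ethenyl]benzene; 13 4-(3,5-dimethoxybenzoyl)-3,5-bis[(4-methoxybenzyl)oxy]benzaldehyde
Product: 15 (3,5-dimethoxyphenyl){4-[hydroxy({2,6-bis[(4-methoxybenzyl)oxy]-4-[(E)-2-(4-methoxyphenyl)ethenyl]phenyl})methyl]-2,6-bis[(4-methoxybenzyl)oxy]phenyl}methanone (racemic carbinol), via aryllithium 14 (not isolated)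
Conditions: 7, n-BuLi (1.0 equiv), THF, −78 °C; then 13, THF, −78 °C; sat. aq. NH4Cl
Reagents that add atoms: none
Why: Bromine–lithium exchange is faster than any reaction of the stilbene, and 1,2-addition of the aryllithium should occur only at the aldehyde because the ketone is shielded by two ortho benzyloxy groups; the new carbinol centre is removed in step 8.

Step 8
Reactants: 15 racemic carbinol
Product: 16 (3,5-dimethoxyphenyl){4-({2,6-bis[(4-methoxybenzyl)oxy]-4-[(E)-2-(4-methoxyphenyl)ethenyl]phenyl}carbonyl)-2,6-bis[(4-methoxybenzyl)oxy]phenyl}methanone (diketone)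
Conditions: Dess–Martin periodinane, pyridine, CH2Cl2, 0 °C → rt
Reagents that add atoms: none
Why: Buffered Dess–Martin oxidation should convert the acid-sensitive, hindered diaryl carbinol into the ketone without ionising it.

Step 9
Reactants: 16 diketone
Product: 17 bis(hydrazone) of 16 (both C=O replaced by C=N–NH2, C=N geometry of no consequence)
Conditions: N2H4·H2O (large excess), AcOH (cat.), n-BuOH, 110 °C, sealed tube, argon
Reagents that add atoms: hydrazine (used as the hydrate), NN
Why: Acid-catalysed condensation with a large excess of hydrazine under forcing conditions should convert both ketones, one hydrazine per carbonyl, since each has one unhindered aryl flank; the excess suppresses azine formation and argon excludes diimide reduction of the stilbene.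

Step 10
Reactants: 17 bis(hydrazone)
Product: 20 (2R,3S)-3-{(2R,3S)-3-(3,5-dimethoxyphenyl)-4-[(4-methoxybenzyl)oxy]-2-(4-methoxyphenyl)-2,3-dihydrobenzofuran-6-yl}-4-[(4-methoxybenzyl)oxy]-2-(4-methoxyphenyl)-6-[(E)-2-(4-methoxyphenyl)ethenyl]-2,3-dihydrobenzofuran (cis,cis-bis(dihydrobenzofuran)), via bis(diaryldiazomethane) 18 (not isolated), via ring E monocyclised diazo compound 19 (not isolated)
Conditions: MnO2 (activated, excess), CH2Cl2, 0 °C → rt, dark; filter (Celite); filtrate added slowly to Rh2(PTAD)4 (2 mol %, enantiomer chosen for the configuration of 20), CH2Cl2, 0 °C → rt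
Reagents that add atoms: none
Why: MnO2 dehydrogenates both hydrazones to the bis(diaryldiazomethane) 18, and Rh2(PTAD)4 then converts each diazo carbon, with loss of N2, into a donor/donor rhodium carbene that inserts into a benzylic C–H bond of an ortho 4-methoxybenzyloxy group through a concerted, asynchronous, hydride-transfer-like three-centre transition state, forming the C2–C3 bond. The closest known reaction type is the enantioselective intramolecular C–H insertion of diaryl rhodium carbenes into aryl benzyl ethers, which gives cis-2,3-diaryl-2,3-dihydrobenzofurans. Each dihydrofuran (ring E on ring B and ring D on ring A, in either order; 19 is drawn with ring E closed first) is closed as a five-membered ring by 1,5-C–H insertion across the preformed C3a–C7a–O1–CH2 tether. C3 of each ring is set by the chiral carboxylate ligands, which decide the face of the carbene that meets the C–H bond (3S in both rings, since both carbenes have the same local environment of one 2,6-dioxygenated aryl and one meta-substituted aryl group), and C2 is set cis to C3 (2R) by the concerted insertion; because two catalyst-controlled events are chained, a minor-sense event ends up in a separable diastereomer. The step needs site selectivity, secured because only the ortho OCH2Ar hydrogens are in 1,5 reach of each carbene and the two ortho ethers of each ring are equivalent by rotation about the aryl–carbene bond, and it needs chemoselectivity over the stilbene and over azine formation, secured by the low electrophilicity of donor/donor carbenes, the activation of the C–H bond by oxygen and the anisyl group, and slow addition at high dilution.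

Step 11
Reactants: 20 cis,cis-bis(dihydrobenzofuran)
Product: 21 (2R,3S)-3-[(2R,3S)-3-(3,5-dimethoxyphenyl)-4-hydroxy-2-(4-methoxyphenyl)-2,3-dihydrobenzofuran-6-yl]-2-(4-methoxyphenyl)-6-[(E)-2-(4-methoxyphenyl)ethenyl]-2,3-dihydrobenzofuran-4-ol (cis,cis-diphenol)
Conditions: BCl3 (1 M in CH2Cl2), pentamethylbenzene, CH2Cl2, −78 °C; MeOH quench at −78 °C, then aq. NaHCO3
Reagents that add atoms: none
Why: Lewis-acid debenzylation with a non-basic cation scavenger should cleave the two remaining aryl PMB ethers at low temperature, pentamethylbenzene trapping the 4-methoxybenzyl cation before it can alkylate the electron-rich rings, while the methyl ethers and the stilbene are inert and any C2 epimerisation is towards the wanted trans series.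

Step 12
Reactants: 21 cis,cis-diphenol
Product: 22 (2S,3S)-3-[(2S,3S)-3-(3,5-dihydroxyphenyl)-4-hydroxy-2-(4-hydroxyphenyl)-2,3-dihydrobenzofuran-6-yl]-2-(4-hydroxyphenyl)-6-[(E)-2-(4-hydroxyphenyl)ethenyl]-2,3-dihydrobenzofuran-4-ol (CNP0248228.2)
Conditions: BBr3 (excess), CH2Cl2, −78 °C → rt; MeOH then H2O, 0 °C
Reagents that add atoms: none
Why: BBr3 cleaves the five aryl methyl ethers, and reversible Lewis-acid ionisation of each benzylic C2–O bond (a cation stabilised by the 4-oxyphenyl group) should let C2 equilibrate to the more stable 2,3-trans arrangement while the catalyst-set C3 centres stay untouched, so (2R,3S) becomes (2S,3S) in both rings.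

## Compound list

1 | methyl 4-bromo-3,5-dihydroxybenzoate | COC(=O)c1cc(O)c(Br)c(O)c1 | starting material
2 | 4-methoxybenzyl chloride | COc1ccc(CCl)cc1 | starting material
3 | methyl 4-bromo-3,5-bis[(4-methoxybenzyl)oxy]benzoate | COC(=O)c1cc(OCc2ccc(OC)cc2)c(Br)c(OCc2ccc(OC)cc2)c1 | intermediate
4 | {4-bromo-3,5-bis[(4-methoxybenzyl)oxy]phenyl}methanol | OCc1cc(OCc2ccc(OC)cc2)c(Br)c(OCc2ccc(OC)cc2)c1 | intermediate
5 | 4-bromo-3,5-bis[(4-methoxybenzyl)oxy]benzaldehyde | O=Cc1cc(OCc2ccc(OC)cc2)c(Br)c(OCc2ccc(OC)cc2)c1 | intermediate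
6 | diethyl (4-methoxybenzyl)phosphonate | CCOP(=O)(Cc1ccc(OC)cc1)OCC | starting material
7 | (E)-2-bromo-1,3-bis[(4-methoxybenzyl)oxy]-5-[2-(4-methoxyphenyl)ethenyl]benzene | COc1ccc(/C=C/c2cc(OCc3ccc(OC)cc3)c(Br)c(OCc3ccc(OC)cc3)c2)cc1 | intermediate
8 | 2-bromo-5-(dimethoxymethyl)-1,3-bis[(4-methoxybenzyl)oxy]benzene | COC(OC)c1cc(OCc2ccc(OC)cc2)c(Br)c(OCc2ccc(OC)cc2)c1 | intermediate
9 | N,3,5-trimethoxy-N-methylbenzamide | CON(C)C(=O)c1cc(OC)cc(OC)c1 | starting material
10 | {4-(dimethoxymethyl)-2,6-bis[(4-methoxybenzyl)oxy]phenyl}lithium | [Li]c1c(OCc2ccc(OC)cc2)cc(C(OC)OC)cc1OCc1ccc(OC)cc1 | intermediate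
11 | tetrahedral lithium adduct of 10 and 9 (lithium alkoxide of the N-methoxy-N-methyl hemiaminal) | [Li]OC(N(C)OC)(c1cc(OC)cc(OC)c1)c1c(OCc2ccc(OC)cc2)cc(C(OC)OC)cc1OCc1ccc(OC)cc1 | intermediate
12 | {4-(dimethoxymethyl)-2,6-bis[(4-methoxybenzyl)oxy]phenyl}(3,5-dimethoxyphenyl)methanone | COC(OC)c1cc(OCc2ccc(OC)cc2)c(C(=O)c2cc(OC)cc(OC)c2)c(OCc2ccc(OC)cc2)c1 | intermediate
13 | 4-(3,5-dimethoxybenzoyl)-3,5-bis[(4-methoxybenzyl)oxy]benzaldehyde | O=Cc1cc(OCc2ccc(OC)cc2)c(C(=O)c2cc(OC)cc(OC)c2)c(OCc2ccc(OC)cc2)c1 | intermediate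
14 | {2,6-bis[(4-methoxybenzyl)oxy]-4-[(E)-2-(4-methoxyphenyl)ethenyl]phenyl}lithium | [Li]c1c(OCc2ccc(OC)cc2)cc(/C=C/c2ccc(OC)cc2)cc1OCc1ccc(OC)cc1 | intermediate
15 | racemic carbinol: ring B ketone of 13 retained, aldehyde carbon now CH(OH) bonded to C4 of ring A | OC(c1cc(OCc2ccc(OC)cc2)c(C(=O)c2cc(OC)cc(OC)c2)c(OCc2ccc(OC)cc2)c1)c1c(OCc2ccc(OC)cc2)cc(/C=C/c2ccc(OC)cc2)cc1OCc1ccc(OC)cc1 | intermediate
16 | diketone: ring C–CO–ring B–CO–ring A, rings A and B each with two ortho PMB ethers, ring A with the E-4-methoxystyryl group | O=C(c1cc(OCc2ccc(OC)cc2)c(C(=O)c2cc(OC)cc(OC)c2)c(OCc2ccc(OC)cc2)c1)c1c(OCc2ccc(OC)cc2)cc(/C=C/c2ccc(OC)cc2)cc1OCc1ccc(OC)cc1 | intermediate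
17 | bis(hydrazone) of 16 | NN=C(c1cc(OCc2ccc(OC)cc2)c(C(=NN)c2cc(OC)cc(OC)c2)c(OCc2ccc(OC)cc2)c1)c1c(OCc2ccc(OC)cc2)cc(/C=C/c2ccc(OC)cc2)cc1OCc1ccc(OC)cc1 | intermediate
18 | bis(diaryldiazomethane) from 17 | [N-]=[N+]=C(c1cc(OCc2ccc(OC)cc2)c(C(=[N+]=[N-])c2cc(OC)cc(OC)c2)c(OCc2ccc(OC)cc2)c1)c1c(OCc2ccc(OC)cc2)cc(/C=C/c2ccc(OC)cc2)cc1OCc1ccc(OC)cc1 | intermediate
19 | monocyclised diazo compound: ring E closed as the (2R,3S)-cis-dihydrobenzofuran, diazo group between rings A and B still present | [N-]=[N+]=C(c1c(OCc2ccc(OC)cc2)cc(/C=C/c2ccc(OC)cc2)cc1OCc1ccc(OC)cc1)c1cc(OCc3ccc(OC)cc3)c2c(c1)O[C@@H](c1ccc(OC)cc1)[C@H]2c1cc(OC)cc(OC)c1 | intermediate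
20 | cis,cis-bis(dihydrobenzofuran), (2R,3S) in ring D and (2R,3S) in ring E, one PMB ether on C4 of each benzofuran, five methyl ethers | COc1ccc(/C=C/c2cc(OCc4ccc(OC)cc4)c3c(c2)O[C@@H](c2ccc(OC)cc2)[C@H]3c2cc(OCc4ccc(OC)cc4)c3c(c2)O[C@@H](c2ccc(OC)cc2)[C@H]3c2cc(OC)cc(OC)c2)cc1 | intermediate
21 | cis,cis-diphenol, (2R,3S) in both rings, free 4-OH on both benzofurans, five methyl ethers | COc1ccc(/C=C/c2cc(O)c3c(c2)O[C@@H](c2ccc(OC)cc2)[C@H]3c2cc(O)c3c(c2)O[C@@H](c2ccc(OC)cc2)[C@H]3c2cc(OC)cc(OC)c2)cc1 | intermediate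
22 | CNP0248228.2, (2S,3S) trans in ring D and (2S,3S) trans in ring E, E-stilbene | Oc1ccc(/C=C/c2cc(O)c3c(c2)O[C@H](c2ccc(O)cc2)[C@H]3c2cc(O)c3c(c2)O[C@H](c2ccc(O)cc2)[C@H]3c2cc(O)cc(O)c2)cc1 | target

## Step count and risks

Total steps: 12. Longest linear sequence: 11 steps (1, 2, 3, 5, 6, 7, 8, 9, 10, 11, 12); step 4 is the convergent branch.

Most likely to fail:

**Step 10.** Two diazo groups in one molecule may couple between molecules (azine and oligomer formation), and catalyst control in the second insertion may erode once the first ring is in place, giving diastereomer mixtures. The fallback decouples the two insertions and closes ring E before ring A is attached. It sets out from 12, isolated from step 6 by quenching with aqueous NH4Cl instead of HCl. Condensation with hydrazine hydrate (AcOH cat., n-BuOH, 110 °C) should give the mono-hydrazone F1. MnO2 in CH2Cl2 should give the mono-diazo compound F2, used as the filtered solution. Rh2(PTAD)4 of the appropriate hand should then give the cis-dihydrobenzofuran acetal F3 by a single insertion of the precedented kind. 1 M HCl in THF frees the aldehyde F4. Aryllithium 14, made from 7 as in step 7, adds to give the carbinol F5. Dess–Martin oxidation gives the ketone F6, and hydrazine gives the hydrazone F7. MnO2 then gives the diazo compound 19 and the appropriate Rh2(PTAD)4 enantiomer closes ring D, so the fallback comes back to the route at 20.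

**Step 9.** Condensation may stall at carbonyl groups that are each shielded and deactivated by two ortho benzyloxy groups, and long heating with hydrazine invites diimide-type reduction of the stilbene if air enters. The fallback activates the carbonyls as thiocarbonyls. From 16, Lawesson's reagent in toluene at 100 °C should give the bis(thioketone) F8. Hydrazine hydrate in THF at 0 °C → rt then exchanges sulfur for the hydrazone nitrogen with loss of H2S and returns to the route at 17.

**Step 12.** Cleavage of five methyl ethers may be incomplete, the Lewis acid may divert ring-opened benzylic cations into rearranged material, and acid may oligomerise the stilbene. The fallback separates epimerisation from demethylation and cleaves the methyl ethers by nucleophilic instead of Lewis-acid chemistry. From 21, brief treatment with CF3CO2H in CH2Cl2 at 0 °C should equilibrate both C2 centres to trans, giving the trans,trans-diphenol pentamethyl ether F9. NaSEt (large excess) in DMF at 140 °C then removes the five methyl groups by SN2 attack of thiolate on the methyl carbons, with no cation at C2, and acidification gives 22.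

Further compounds
F1 | step 10 | mono-hydrazone of 12 | COC(OC)c1cc(OCc2ccc(OC)cc2)c(C(=NN)c2cc(OC)cc(OC)c2)c(OCc2ccc(OC)cc2)c1
F2 | step 10 | mono-diazo compound from F1 | COC(OC)c1cc(OCc2ccc(OC)cc2)c(C(=[N+]=[N-])c2cc(OC)cc(OC)c2)c(OCc2ccc(OC)cc2)c1
F3 | step 10 | (2R,3S)-6-(dimethoxymethyl)-3-(3,5-dimethoxyphenyl)-4-[(4-methoxybenzyl)oxy]-2-(4-methoxyphenyl)-2,3-dihydrobenzofuran | COC(OC)c1cc(OCc3ccc(OC)cc3)c2c(c1)O[C@@H](c1ccc(OC)cc1)[C@H]2c1cc(OC)cc(OC)c1
F4 | step 10 | (2R,3S)-3-(3,5-dimethoxyphenyl)-4-[(4-methoxybenzyl)oxy]-2-(4-methoxyphenyl)-2,3-dihydrobenzofuran-6-carbaldehyde | O=Cc1cc(OCc3ccc(OC)cc3)c2c(c1)O[C@@H](c1ccc(OC)cc1)[C@H]2c1cc(OC)cc(OC)c1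
F5 | step 10 | carbinol from F4 and 14 (mixture of epimers at the carbinol carbon) | OC(c1c(OCc2ccc(OC)cc2)cc(/C=C/c2ccc(OC)cc2)cc1OCc1ccc(OC)cc1)c1cc(OCc3ccc(OC)cc3)c2c(c1)O[C@@H](c1ccc(OC)cc1)[C@H]2c1cc(OC)cc(OC)c1
F6 | step 10 | ketone from F5 | O=C(c1c(OCc2ccc(OC)cc2)cc(/C=C/c2ccc(OC)cc2)cc1OCc1ccc(OC)cc1)c1cc(OCc3ccc(OC)cc3)c2c(c1)O[C@@H](c1ccc(OC)cc1)[C@H]2c1cc(OC)cc(OC)c1
F7 | step 10 | hydrazone of F6 | NN=C(c1c(OCc2ccc(OC)cc2)cc(/C=C/c2ccc(OC)cc2)cc1OCc1ccc(OC)cc1)c1cc(OCc3ccc(OC)cc3)c2c(c1)O[C@@H](c1ccc(OC)cc1)[C@H]2c1cc(OC)cc(OC)c1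
F8 | step 9 | bis(thioketone) from 16 | S=C(c1cc(OCc2ccc(OC)cc2)c(C(=S)c2cc(OC)cc(OC)c2)c(OCc2ccc(OC)cc2)c1)c1c(OCc2ccc(OC)cc2)cc(/C=C/c2ccc(OC)cc2)cc1OCc1ccc(OC)cc1
F9 | step 12 | trans,trans-diphenol pentamethyl ether, (2S,3S) in both rings | COc1ccc(/C=C/c2cc(O)c3c(c2)O[C@H](c2ccc(OC)cc2)[C@H]3c2cc(O)c3c(c2)O[C@H](c2ccc(OC)cc2)[C@H]3c2cc(OC)cc(OC)c2)cc1
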